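**Retrosynthetic overview**

1. Numbering used throughout: C1/C2 epoxide, C3 ketone, C4=C5 (C15 methyl on C4), C6 (lactone O), C7, C8 (tiglate), C9, C10 (carbinol, C14 methyl), C11 (=C13H2), C12 (lactone C=O).
2. The C3 ketone comes from a C3 carbinol, formed when a Nozaki–Hiyama–Kishi reaction between a (Z)-C4 alkenyl bromide and a C3 epoxy aldehyde closes the ten-membered ring; the C8 tiglate is put on just before.
3. The α-methylene-γ-lactone (O, C12, C11, C7, C6) comes from CO2 and a C11 alkenyllithium. The enabling feature is that C6 and C8 both carry oxygen and flank C7, which bears C11, and C6 is allylic to C4=C5. A six-membered cyclic sulfate ring (O–C6–C7–C8–O–S) therefore activates C6–O with C7–C11 anti-periplanar to it, and the carboxylate born on C11 closes the lactone with inversion to the cis ring fusion, leaving sulfate on C8.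
4. The C6/C7/C8 triad is built on a temporary butenolide (C5 carbonyl, ring O on C8) made from (R)-linalool (C10). C8 is set by proline aminoxylation, C7 by anti conjugate addition, C6 by anti enolate hydroxylation, and C1/C2 by Sharpless epoxidation.
5. Ring order: butenolide (temporary), oxirane, cyclic sulfate (temporary), γ-lactone, ten-membered carbocycle.

Key step: step 15

Assumption: commercial (R)-(−)-linalool is taken to be of high enantiomeric purity; the C3 carbinol of 34 forms as an epimer mixture that converges on oxidation.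

**Route**

Step 1
Reactants: 1 (R)-(−)-linalool
Product: 2 linalool triethylsilyl ether
Conditions: TESOTf, 2,6-lutidine, CH2Cl2, −78 → 0 °C
Reagents that add atoms: triethylsilyl trifluoromethanesulfonate, CC[Si](CC)(CC)OS(=O)(=O)C(F)(F)F
Why: Silyl ether formation on the tertiary allylic alcohol with a silyl triflate; C10 comes unchanged from the chiral pool.

Step 2
Reactants: 2 linalool triethylsilyl ether
Product: 3 C7 aldehyde
Conditions: O3 (1.0 equiv, Sudan Red 7B end point), NaHCO3, CH2Cl2/MeOH, −78 °C; then Me2S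
Reagents that add atoms: ozone, [O-][O+]=O
Why: Chemoselective ozonolysis with reductive work-up, because the electron-rich trisubstituted alkene reacts much faster than the hindered vinyl group on the quaternary silyloxy carbon.

Step 3
Reactants: 3 C7 aldehyde; 4 ethyl 2-[bis(2-methylphenoxy)phosphoryl]acetate
Product: 6 (Z)-γ-anilinooxy enoate, via α-anilinooxy aldehyde 5 (not isolated)
Conditions: PhNO, L-proline (20 mol%), MeCN, −20 °C; then 4, NaH, THF, −78 → 0 °C
Reagents that add atoms: nitrosobenzene, O=Nc1ccccc1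
Why: Proline enamine catalysis (α-aminoxylation, O-selective nitroso aldol) sets C8 (R) by catalyst control from L-proline, and the labile aldehyde is trapped in the same flask by a Z-selective Horner–Wadsworth–Emmons olefination with a diaryl phosphonoacetate.

Step 4
Reactants: 6 (Z)-γ-anilinooxy enoate
Product: 8 butenolide, via (Z)-γ-hydroxy enoate 7 (not isolated)
Conditions: Cu(OAc)2 (30 mol%), EtOH, 23 °C; then toluene, 50 °C
Reagents that add atoms: none
Why: Copper-catalysed N–O cleavage frees the C8 hydroxyl, which lactonises onto the cis ester (transesterification) to give the butenolide without touching a stereocentre.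

Step 5
Reactants: 8 butenolide; 9 (Z)-but-2-ene-1,4-diol
Product: 10 (E)-allylic alcohol
Conditions: Hoveyda–Grubbs II catalyst (10 mol%), 9 (5 equiv), CH2Cl2, 40 °C
Reagents that add atoms: none
Why: Olefin cross-metathesis of a hindered, non-dimerising vinyl group with an excess of a reactive allylic diol should give the E-alkene under thermodynamic control, the electron-poor butenolide alkene being a spectator.

Step 6
Reactants: 10 (E)-allylic alcohol
Product: 11 epoxy alcohol
Conditions: Ti(OiPr)4, L-(+)-diethyl tartrate, t-BuOOH, 4 Å MS, CH2Cl2, −20 °C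
Reagents that add atoms: tert-butyl hydroperoxide, CC(C)(C)OO
Why: Sharpless asymmetric epoxidation, in which the L-(+)-tartrate catalyst sets the trans C1/C2 epoxide (a (2S,3R)-oxiranemethanol) by reagent control, independent of the remote C10 centre.

Step 7
Reactants: 11 epoxy alcohol
Product: 12 primary TBS ether
Conditions: TBSCl, imidazole, CH2Cl2, 0 → 23 °C
Reagents that add atoms: tert-butyldimethylsilyl chloride, CC(C)(C)[Si](C)(C)Cl
Why: Silyl ether formation on the primary hydroxyl under conditions too weakly basic for Payne rearrangement.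

Step 8
Reactants: 12 primary TBS ether; 13 (1-bromoethenyl)trimethylsilane
Product: 15 trans-lactone, via alkenylmagnesium bromide 14 (not isolated)
Conditions: 13, Mg, THF, 23 °C; then CuBr·SMe2 (10 mol%), 12, THF, −78 → −40 °C; aq. NH4Cl
Reagents that add atoms: none
Why: Copper-catalysed conjugate addition of an α-silylvinyl Grignard reagent to the butenolide, in which the nucleophile adds anti to the C8 side chain (1,2-induction on the five-membered ring) and sets C7.

Step 9
Reactants: 15 trans-lactone
Product: 16 all-trans hydroxy lactone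
Conditions: KHMDS, THF, −78 °C; then 2-(phenylsulfonyl)-3-phenyloxaziridine, −78 °C
Reagents that add atoms: 2-(phenylsulfonyl)-3-phenyloxaziridine, O=S(=O)(c1ccccc1)N1OC1c1ccccc1
Why: Davis oxidation of the potassium lactone enolate, where the oxidant approaches anti to the C7 alkenyl group, so the C6 oxygen is placed trans to C11, the configuration that the later SN2 inversion requires.

Step 10
Reactants: 16 all-trans hydroxy lactone
Product: 17 iodoalkene lactone
Conditions: NIS, 2,6-lutidine, (CF3)2CHOH/CH2Cl2, 0 °C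
Reagents that add atoms: N-iodosuccinimide, O=C1CCC(=O)N1I
Why: ipso-Iododesilylation of the alkenylsilane puts iodine on C11 regiospecifically, with lutidine buffering the epoxide and silyl ethers.

Step 11
Reactants: 17 iodoalkene lactone
Product: 18 lactol
Conditions: DIBAL-H (2.3 equiv), CH2Cl2, −78 °C; Rochelle salt
Reagents that add atoms: none
Why: Partial reduction of the lactone to the lactol through a tetrahedral aluminate that is stable at −78 °C, the free C6 hydroxyl only consuming one hydride.

Step 12
Reactants: 19 ethyltriphenylphosphonium bromide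
Product: 21 (1-bromoethyl)triphenylphosphonium bromide, via ethylidene ylide 20 (not isolated)
Conditions: n-BuLi, THF, 0 °C; then added to Br2, THF, −78 °C
Reagents that add atoms: bromine, BrBr
Why: Electrophilic α-bromination of a phosphorus ylide by inverse addition to bromine gives the α-bromo phosphonium salt.

Step 13
Reactants: 18 lactol; 21 (1-bromoethyl)triphenylphosphonium bromide
Product: 23 (Z)-bromoalkene diol, via bromo ylide 22 (not isolated)
Conditions: 21 (3 equiv), NaHMDS (3 equiv), THF, −78 °C; then 18 pre-treated with NaHMDS (2 equiv); −78 → 0 °C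
Reagents that add atoms: none
Why: Wittig olefination of the open hydroxy-aldehyde form of the lactol with an α-halo ylide should give the (Z)-2-bromoalk-2-ene under kinetic control (bromine cis to C6), while C6 is carried as its alkoxide against epimerisation and ring opening frees the C8 hydroxyl.

Step 14
Reactants: 23 (Z)-bromoalkene diol
Product: 24 cyclic sulfate
Conditions: NaH (2.2 equiv), THF, −20 °C; then 1,1'-sulfonyldiimidazole, −20 → 0 °C
Reagents that add atoms: 1,1'-sulfonyldiimidazole, O=S(=O)(n1ccnc1)n1ccnc1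
Why: Double sulfonylation of the anti-1,3-diol dianion closes the six-membered cyclic sulfate (O–C6–C7–C8–O–S) without touching a stereocentre, activating the allylic C6–O bond and masking C8–O at once.

Step 15
Reactants: 24 cyclic sulfate; 25 carbon dioxide
Product: 29 cis-fused α-methylene lactone alcohol, via alkenyllithium 26 (not isolated), via lithium carboxylate 27 (not isolated), via lactone sulfate monoester 28 (not isolated)
Conditions: t-BuLi (2.05 equiv), Et2O, −78 °C, 5 min; transfer into CO2-saturated THF, −78 °C; then DMF, → 23 °C; then conc. H2SO4 (cat.), H2O (2 equiv), THF, 0 → 23 °C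
Reagents that add atoms: none
Why: Proposed new method: selective iodine–lithium exchange at the 1-iodoethenyl group (alkenyl iodide far faster than alkenyl bromide with 2 equiv of t-BuLi at −78 °C) gives alkenyllithium 26, which adds to CO2 (C11–C12 bond), and on warming carboxylate 27 opens the cyclic sulfate at the allylic carbon C6 (O–C6 bond) to give 28, whose C8 sulfate monoester is hydrolysed with catalytic acid. The closest known reaction types are the carboxylation of alkenyllithiums with CO2 and the opening of cyclic sulfates by carboxylate nucleophiles followed by mild acidic hydrolysis of the sulfate ester; joining them into one carboxylative lactonisation is the new element. The γ-lactone (O, C12, C11, C7, C6) closes in the 5-exo-tet mode. C6 is set by SN2 inversion: in the chair of the cyclic sulfate with the C11 and C9 substituents equatorial and C5 axial, the C7–C11 bond is anti-periplanar to the C6–O bond, so the carboxylate can only attack from the rear and the cis ring fusion of the target results, C7 and C8 being untouched. The step needs regioselectivity for C6 over C8 and chemoselectivity for the iodide; the first should be secured by allylic activation of C6 and the neopentyl-like shielding of C8 by the C9–C10 quaternary unit, the second by the rate gap between iodide and bromide in halogen–lithium exchange. C-Alkylation of 26 is excluded by ring size, because C6 and C8 are both bonded to C7 (three-membered ring) and SN2' attack at C4 would be 5-endo.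

Step 16
Reactants: 29 cis-fused α-methylene lactone alcohol; 30 tigloyl chloride
Product: 31 C8 tiglate
Conditions: pyridine, DMAP (cat.), CH2Cl2, 0 → 23 °C
Reagents that add atoms: none
Why: Acylation of the only free hydroxyl directly after its release, which also removes the risk of lactone migration from O6 to O8; the E-configured tiglate is the stable isomer.

Step 17
Reactants: 31 C8 tiglate
Product: 32 C3,C10-diol
Conditions: HF·pyridine, pyridine, THF, 0 → 23 °C
Reagents that add atoms: none
Why: Buffered fluoride-mediated desilylation cleaves the primary TBS and tertiary TES ethers, while ester, lactone, epoxide and alkenyl bromide should be inert.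

Step 18
Reactants: 32 C3,C10-diol
Product: 33 epoxy aldehyde
Conditions: Dess–Martin periodinane, NaHCO3, CH2Cl2, 0 °C
Reagents that add atoms: none
Why: Dess–Martin oxidation of the primary epoxy alcohol; the tertiary C10 hydroxyl cannot be oxidised and the epoxide carbon C2 does not epimerise under buffered conditions.

Step 19
Reactants: 33 epoxy aldehyde
Product: 34 macrocyclic allylic alcohol
Conditions: CrCl2 (10 equiv), NiCl2 (5 mol%), DMSO/THF, 23 → 45 °C, 2 mM, slow addition
Reagents that add atoms: none
Why: Intramolecular Nozaki–Hiyama–Kishi reaction, in which the alkenylchromium formed from the (Z)-alkenyl bromide with retention adds only to the aldehyde and closes the ten-membered ring (C3–C4), the cis-fused lactone holding both chains on one face; the new C3 centre is lost in step 20.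

Step 20
Reactants: 34 macrocyclic allylic alcohol
Product: 35 target CNP0383091.1
Conditions: Dess–Martin periodinane, NaHCO3, CH2Cl2, 0 → 23 °C
Reagents that add atoms: none
Why: Dess–Martin oxidation of the secondary allylic alcohol to the (Z)-enone under neutral conditions that leave the tertiary alcohol, epoxide, both esters and the alkene geometry intact.

**Compound list**

"Side chain A" is the C8 substituent of 12; "target numbering" is that of the overview.

1 | (R)-(−)-linalool, (3R)-3,7-dimethylocta-1,6-dien-3-ol | C=C[C@](C)(O)CCC=C(C)C | starting material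
2 | (3R)-3,7-dimethyl-3-(triethylsilyloxy)octa-1,6-diene | C=C[C@](C)(O[Si](CC)(CC)CC)CCC=C(C)C | intermediate
3 | (4R)-4-methyl-4-(triethylsilyloxy)hex-5-enal | C=C[C@](C)(O[Si](CC)(CC)CC)CCC=O | intermediate
4 | ethyl 2-[bis(2-methylphenoxy)phosphoryl]acetate | CCOC(=O)CP(=O)(Oc1ccccc1C)Oc1ccccc1C | starting material
5 | (2R,4R)-2-(anilinooxy)-4-methyl-4-(triethylsilyloxy)hex-5-enal | C=C[C@](C)(O[Si](CC)(CC)CC)C[C@@H](ONc1ccccc1)C=O | intermediate
6 | ethyl (2Z,4R,6R)-4-(anilinooxy)-6-methyl-6-(triethylsilyloxy)octa-2,7-dienoate | C=C[C@](C)(O[Si](CC)(CC)CC)C[C@@H](ONc1ccccc1)/C=C\C(=O)OCC | intermediate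
7 | ethyl (2Z,4R,6R)-4-hydroxy-6-methyl-6-(triethylsilyloxy)octa-2,7-dienoate | C=C[C@](C)(O[Si](CC)(CC)CC)C[C@@H](O)/C=C\C(=O)OCC | intermediate
8 | (5R)-5-[(2R)-2-methyl-2-(triethylsilyloxy)but-3-en-1-yl]furan-2(5H)-one | C=C[C@](C)(O[Si](CC)(CC)CC)C[C@H]1OC(=O)C=C1 | intermediate
9 | (Z)-but-2-ene-1,4-diol | OC/C=C\CO | starting material
10 | (5R)-5-[(2R,3E)-5-hydroxy-2-methyl-2-(triethylsilyloxy)pent-3-en-1-yl]furan-2(5H)-one | OC/C=C/[C@](C)(O[Si](CC)(CC)CC)C[C@H]1OC(=O)C=C1 | intermediate
11 | (5R)-5-{(2R)-2-[(2R,3S)-3-(hydroxymethyl)oxiran-2-yl]-2-(triethylsilyloxy)propyl}furan-2(5H)-one | OC[C@@H]1O[C@H]1[C@](C)(O[Si](CC)(CC)CC)C[C@H]1OC(=O)C=C1 | intermediate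
12 | (5R)-5-{(2R)-2-[(2R,3S)-3-(tert-butyldimethylsilyloxymethyl)oxiran-2-yl]-2-(triethylsilyloxy)propyl}furan-2(5H)-one (the 5-substituent is side chain A) | CC(C)(C)[Si](C)(C)OC[C@@H]1O[C@H]1[C@](C)(O[Si](CC)(CC)CC)C[C@H]1OC(=O)C=C1 | intermediate
13 | (1-bromoethenyl)trimethylsilane | C=C(Br)[Si](C)(C)C | starting material
14 | [1-(trimethylsilyl)ethenyl]magnesium bromide | C=C([Mg]Br)[Si](C)(C)C | intermediate
15 | (4S,5R)-5-(side chain A)-4-[1-(trimethylsilyl)ethenyl]oxolan-2-one, 4,5-trans | CC(C)(C)[Si](C)(C)OC[C@@H]1O[C@H]1[C@](C)(O[Si](CC)(CC)CC)C[C@H]1OC(=O)C[C@@H]1C(=C)[Si](C)(C)C | intermediate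
16 | (3S,4S,5R)-3-hydroxy-5-(side chain A)-4-[1-(trimethylsilyl)ethenyl]oxolan-2-one, all-trans | CC(C)(C)[Si](C)(C)OC[C@@H]1O[C@H]1[C@](C)(O[Si](CC)(CC)CC)C[C@H]1OC(=O)[C@@H](O)[C@@H]1C(=C)[Si](C)(C)C | intermediate
17 | (3S,4S,5R)-3-hydroxy-4-(1-iodoethenyl)-5-(side chain A)oxolan-2-one | CC(C)(C)[Si](C)(C)OC[C@@H]1O[C@H]1[C@](C)(O[Si](CC)(CC)CC)C[C@H]1OC(=O)[C@@H](O)[C@@H]1C(=C)I | intermediate
18 | (3S,4S,5R)-4-(1-iodoethenyl)-5-(side chain A)oxolane-2,3-diol, anomer mixture at C2 | CC(C)(C)[Si](C)(C)OC[C@@H]1O[C@H]1[C@](C)(O[Si](CC)(CC)CC)C[C@H]1OC(O)[C@@H](O)[C@@H]1C(=C)I | intermediate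
19 | ethyltriphenylphosphonium bromide | CC[P+](c1ccccc1)(c1ccccc1)c1ccccc1.[Br-] | starting material
20 | ethylidene(triphenyl)phosphorane | CC=P(c1ccccc1)(c1ccccc1)c1ccccc1 | intermediate
21 | (1-bromoethyl)triphenylphosphonium bromide, racemic | CC(Br)[P+](c1ccccc1)(c1ccccc1)c1ccccc1.[Br-] | intermediate
22 | (1-bromoethylidene)triphenylphosphorane | CC(Br)=P(c1ccccc1)(c1ccccc1)c1ccccc1 | intermediate
23 | open-chain diol (target numbering): (4Z)-4-bromo-4,5-ene, 6-OH and 8-OH (6,8-anti, C6 epimeric to the target), 7-(1-iodoethenyl), 10-OTES, 1,2-epoxide, 3-OTBS; C1, C2, C7, C8, C10 as in the target | CC(C)(C)[Si](C)(C)OC[C@@H]1O[C@H]1[C@](C)(O[Si](CC)(CC)CC)C[C@@H](O)[C@H]([C@H](O)/C=C(/C)Br)C(=C)I | intermediate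
24 | 6,8-cyclic sulfate of 23 (1,3,2-dioxathiane 2,2-dioxide containing C6, C7, C8) | CC(C)(C)[Si](C)(C)OC[C@@H]1O[C@H]1[C@](C)(O[Si](CC)(CC)CC)C[C@H]1OS(=O)(=O)O[C@H](/C=C(/C)Br)[C@@H]1C(=C)I | intermediate
25 | carbon dioxide | O=C=O | starting material
26 | C11 alkenyllithium derived from 24 | CC(C)(C)[Si](C)(C)OC[C@@H]1O[C@H]1[C@](C)(O[Si](CC)(CC)CC)C[C@H]1OS(=O)(=O)O[C@H](/C=C(/C)Br)[C@@H]1C(=C)[Li] | intermediate
27 | lithium C12 carboxylate (2-substituted acrylate) of the cyclic sulfate | CC(C)(C)[Si](C)(C)OC[C@@H]1O[C@H]1[C@](C)(O[Si](CC)(CC)CC)C[C@H]1OS(=O)(=O)O[C@H](/C=C(/C)Br)[C@@H]1C(=C)C(=O)[O-].[Li+] | intermediate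
28 | cis-fused 6,12-lactone with lithium sulfate monoester on O8 | C=C1C(=O)O[C@@H](/C=C(/C)Br)[C@H]1[C@H](OS(=O)(=O)[O-])C[C@@](C)(O[Si](CC)(CC)CC)[C@@H]1O[C@H]1CO[Si](C)(C)C(C)(C)C.[Li+] | intermediate
29 | cis-fused α-methylene-γ-lactone (C6 as in the target) with 8-OH, (4Z)-4-bromoalkene, 10-OTES, 1,2-epoxide, 3-OTBS | C=C1C(=O)O[C@@H](/C=C(/C)Br)[C@H]1[C@H](O)C[C@@](C)(O[Si](CC)(CC)CC)[C@@H]1O[C@H]1CO[Si](C)(C)C(C)(C)C | intermediate
30 | tigloyl chloride, (2E)-2-methylbut-2-enoyl chloride | C/C=C(\C)C(=O)Cl | starting material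
31 | 8-O-tiglate of 29 | C=C1C(=O)O[C@@H](/C=C(/C)Br)[C@H]1[C@H](OC(=O)/C(C)=C/C)C[C@@](C)(O[Si](CC)(CC)CC)[C@@H]1O[C@H]1CO[Si](C)(C)C(C)(C)C | intermediate
32 | desilylated 31 with free 3-OH (primary) and 10-OH (tertiary) | C=C1C(=O)O[C@@H](/C=C(/C)Br)[C@H]1[C@H](OC(=O)/C(C)=C/C)C[C@@](C)(O)[C@@H]1O[C@H]1CO | intermediate
33 | C3 epoxy aldehyde (open-chain precursor of the ten-membered ring, (4Z)-4-bromoalkene) | C=C1C(=O)O[C@@H](/C=C(/C)Br)[C@H]1[C@H](OC(=O)/C(C)=C/C)C[C@@](C)(O)[C@@H]1O[C@H]1C=O | intermediate
34 | 3-hydroxy macrocycle (3-deoxo-3-hydroxy target, C3 epimer mixture) | C=C1C(=O)O[C@H]2/C=C(/C)C(O)[C@@H]3O[C@H]3[C@](C)(O)C[C@@H](OC(=O)/C(C)=C/C)[C@@H]12 | intermediate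
35 | CNP0383091.1 | C=C1C(=O)O[C@H]2/C=C(/C)C(=O)[C@@H]3O[C@H]3[C@](C)(O)C[C@@H](OC(=O)/C(C)=C/C)[C@@H]12 | target

**Step count and risk**

Total step count: 20. Longest linear sequence: 19 steps (steps 1–11 and 13–20, from 1); step 12 is a one-step branch.

Steps most likely to fail:

- **Step 15 (bears the label).** The carboxylate may open the cyclic sulfate at C8 instead of C6, the organolithium may attack sulfur of the sulfate before CO2 is reached, or bromine–lithium exchange at C4 may compete. The fallback uses known chemistry and separates the two bond formations; it sets out from 23 and comes back to the route at 29. Iodine–lithium exchange on the dilithium alkoxide of 23 (t-BuLi, 4.1 equiv, Et2O, −78 °C) followed by CO2 should give dihydroxy acid F1. Mitsunobu lactonisation (PPh3, DIAD, THF, 0 °C) then activates the allylic C6 hydroxyl and closes the γ-lactone with inversion to give 29.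

- **Step 19.** Oxidative addition of the alkenyl bromide to nickel may be slow, so that reduction of the epoxy aldehyde by chromium(II) or intermolecular coupling takes over. The fallback sets out from 33 and comes back at 35. Pinnick oxidation (NaClO2, NaH2PO4, 2-methylbut-2-ene) gives epoxy acid F5. Palladium-catalysed stannylation of the alkenyl bromide (Me3SnSnMe3, Pd(PPh3)4, dioxane, 80 °C) gives alkenylstannane acid F6. 1-Chloro-N,N,2-trimethylprop-1-en-1-amine converts it to acid chloride F7. An intramolecular acylative Stille coupling (Pd2(dba)3, tri(2-furyl)phosphine, THF, high dilution) then forms C3–C4 at the ketone level and gives 35 directly.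

- **Step 13.** Geometric control with the α-bromo ylide may be poor, and base-induced decomposition of the unprotected α-hydroxy lactol may compete. The fallback sets out from 16 (before iododesilylation) and comes back at 23. DIBAL-H reduction gives silyl lactol F2. Dibromomethylenation (CBr4, PPh3, Zn, CH2Cl2) gives 1,1-dibromoalkene diol F3. Negishi methylation (MeZnCl, Pd(PPh3)4, THF), which replaces selectively the bromine trans to C6, gives (Z)-bromoalkene silane F4, the alkenylsilane being inert. Iododesilylation (NIS, 2,6-lutidine, (CF3)2CHOH) then gives 23.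

Further compounds
F1 | step 15 | dihydroxy acid (C12 acid on C11, free 6-OH and 8-OH, otherwise as 23) | CC(C)(C)[Si](C)(C)OC[C@@H]1O[C@H]1[C@](C)(O[Si](CC)(CC)CC)C[C@@H](O)[C@H]([C@H](O)/C=C(/C)Br)C(=C)C(=O)O
F2 | step 13 | silyl lactol, (3S,4S,5R)-5-(side chain A)-4-[1-(trimethylsilyl)ethenyl]oxolane-2,3-diol | CC(C)(C)[Si](C)(C)OC[C@@H]1O[C@H]1[C@](C)(O[Si](CC)(CC)CC)C[C@H]1OC(O)[C@@H](O)[C@@H]1C(=C)[Si](C)(C)C
F3 | step 13 | 1,1-dibromoalkene diol (4,4-dibromo-4,5-ene, 6-OH, 8-OH, C11 trimethylsilyl) | CC(C)(C)[Si](C)(C)OC[C@@H]1O[C@H]1[C@](C)(O[Si](CC)(CC)CC)C[C@@H](O)[C@H]([C@H](O)C=C(Br)Br)C(=C)[Si](C)(C)C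
F4 | step 13 | (Z)-bromoalkene silane (23 with trimethylsilyl in place of iodine on C11) | CC(C)(C)[Si](C)(C)OC[C@@H]1O[C@H]1[C@](C)(O[Si](CC)(CC)CC)C[C@@H](O)[C@H]([C@H](O)/C=C(/C)Br)C(=C)[Si](C)(C)C
F5 | step 19 | epoxy acid (C3 carboxylic acid of 33) | C=C1C(=O)O[C@@H](/C=C(/C)Br)[C@H]1[C@H](OC(=O)/C(C)=C/C)C[C@@](C)(O)[C@@H]1O[C@H]1C(=O)O
F6 | step 19 | alkenylstannane acid ((4Z)-4-trimethylstannyl analogue of F5) | C=C1C(=O)O[C@@H](/C=C(/C)[Sn](C)(C)C)[C@H]1[C@H](OC(=O)/C(C)=C/C)C[C@@](C)(O)[C@@H]1O[C@H]1C(=O)O
F7 | step 19 | acid chloride of F6 | C=C1C(=O)O[C@@H](/C=C(/C)[Sn](C)(C)C)[C@H]1[C@H](OC(=O)/C(C)=C/C)C[C@@](C)(O)[C@@H]1O[C@H]1C(=O)Cl
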